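**Plan**
- Retrosynthesis: ring C is cut at O1–C2 and C4–C4a together, giving 2,4-diprenylphloroglucinol 8 and the cinnamoyl-type chloride 16; 16 is cut at C2=C3 and at the pyran ring of its chromene, 8 at its two aryl–prenyl bonds.
- Enabling feature: ring A of 8 has one unsubstituted carbon (future C4a) between two hydroxyls made equivalent by a mirror plane (future O1 and 5-OH), and C2–C3–C4 of 16 is a 1,3-dielectrophile, so the annulation has no regiochemical choice and needs no protecting group.
- Forward: ring A is prenylated twice by directed lithiation of tris-MOM phloroglucinol and then unmasked; the chromene of the ring B fragment comes from a propargyl Claisen cascade and is extended to the acryloyl chloride.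
- Ring C is closed last, by bromomagnesium-phenoxide-templated ortho-acylation and oxa-Michael addition in one flask.
- Stereochemistry: C2 is the only stereocenter and is base-labile in a 5-hydroxyflavanone; it forms as a racemate in the annulation, and the (2S) enantiomer is secured in the last step by Noyori–Ikariya asymmetric transfer hydrogenation used as a kinetic resolution under weakly acidic conditions.

Key step: step 9

**Step 1**
Reactants: 1 benzene-1,3,5-triol (phloroglucinol)
Product: 2 1,3,5-tris(methoxymethoxy)benzene
Conditions: NaH (3.3 equiv), MOMCl (3.3 equiv), DMF, 0 °C → rt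
Reagents that add atoms: chloromethyl methyl ether, COCCl
Why: Williamson-type O-alkylation of the phenoxide with the hard chloromethyl ether should give the tris-acetal, whose MOM groups later direct ortho-lithiation and leave under mild acid.

**Step 2**
Reactants: 2 1,3,5-tris(methoxymethoxy)benzene; 3 1-bromo-3-methylbut-2-ene (prenyl bromide)
Product: 5 1,3,5-tris(methoxymethoxy)-2-(3-methylbut-2-en-1-yl)benzene, via aryllithium 4 (not isolated)
Conditions: n-BuLi (1.1 equiv), THF, 0 °C; CuBr·SMe2 (10 mol%), 3, −78 °C → rt
Reagents that add atoms: none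
Why: Directed ortho-metalation between two MOM ethers should give aryllithium 4, which CuBr·SMe2 couples with the allylic bromide at its primary carbon (SN2 allylation), the three ring positions being equivalent.

**Step 3**
Reactants: 5 1,3,5-tris(methoxymethoxy)-2-(3-methylbut-2-en-1-yl)benzene; 3 1-bromo-3-methylbut-2-ene
Product: 7 1,3,5-tris(methoxymethoxy)-2,4-bis(3-methylbut-2-en-1-yl)benzene, via aryllithium 6 (not isolated)
Conditions: n-BuLi (1.1 equiv), THF, 0 °C; CuBr·SMe2 (10 mol%), 3, −78 °C → rt
Reagents that add atoms: none
Why: A second directed ortho-metalation at either of the two equivalent C–H bonds, each again flanked by two MOM ethers, followed by the same SN2 allylation should give a single diprenyl arene.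

**Step 4**
Reactants: 7 1,3,5-tris(methoxymethoxy)-2,4-bis(3-methylbut-2-en-1-yl)benzene
Product: 8 2,4-bis(3-methylbut-2-en-1-yl)benzene-1,3,5-triol
Conditions: HCl (3 M aq.) in MeOH, rt → 40 °C, argon, short reaction time; product used promptly
Reagents that add atoms: none
Why: Acid-catalysed acetal exchange with methanol should remove the three MOM groups, the mild temperature and brief exposure keeping the prenyl groups from cyclizing onto the freed phenols.

**Step 5**
Reactants: 9 4-hydroxybenzaldehyde; 10 3-chloro-3-methylbut-1-yne
Product: 11 4-[(2-methylbut-3-yn-2-yl)oxy]benzaldehyde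
Conditions: K2CO3, KI (cat.), acetone, reflux
Reagents that add atoms: none
Why: Williamson-type O-alkylation of the phenoxide with the tertiary propargylic chloride should give the aryl 1,1-dimethylpropargyl ether.

**Step 6**
Reactants: 11 4-[(2-methylbut-3-yn-2-yl)oxy]benzaldehyde
Product: 12 2,2-dimethyl-2H-chromene-6-carbaldehyde
Conditions: N,N-diethylaniline, 190 °C
Reagents that add atoms: none
Why: Aromatic propargyl Claisen rearrangement, 1,5-hydrogen shift and oxa-6π electrocyclization should follow one another and build the 2,2-dimethylchromene ring, the formyl group para to the oxygen ending at C6.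

**Step 7**
Reactants: 12 2,2-dimethyl-2H-chromene-6-carbaldehyde; 13 propanedioic acid (malonic acid)
Product: 15 (2E)-3-(2,2-dimethyl-2H-chromen-6-yl)prop-2-enoic acid, via arylidenemalonic acid 14 (not isolated)
Conditions: pyridine, piperidine (cat.), 90 °C
Reagents that add atoms: none
Why: Knoevenagel condensation followed by decarboxylation in pyridine (Doebner modification) should give the (E)-acrylic acid under thermodynamic control.

**Step 8**
Reactants: 15 (2E)-3-(2,2-dimethyl-2H-chromen-6-yl)prop-2-enoic acid
Product: 16 (2E)-3-(2,2-dimethyl-2H-chromen-6-yl)prop-2-enoyl chloride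
Conditions: (COCl)2 (1.2 equiv), DMF (cat.), CH2Cl2, 0 °C → rt; volatiles removed, used crude
Reagents that add atoms: oxalyl chloride, O=C(Cl)C(=O)Cl
Why: Chloride transfer through the Vilsmeier-type chloroiminium salt should give the acid chloride at low temperature with only volatile by-products, so that it can be used without purification.

**Step 9**
Reactants: 8 2,4-bis(3-methylbut-2-en-1-yl)benzene-1,3,5-triol; 16 (2E)-3-(2,2-dimethyl-2H-chromen-6-yl)prop-2-enoyl chloride
Product: 19 rac-5,7-dihydroxy-2-(2,2-dimethyl-2H-chromen-6-yl)-6,8-bis(3-methylbut-2-en-1-yl)-2,3-dihydro-4H-chromen-4-one, via tris(bromomagnesium) phenoxide 17 (not isolated), via chalcone 18 (not isolated)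
Conditions: EtMgBr (3.0 equiv), Et2O, 0 °C, solvent exchanged for toluene; 16 (1.0 equiv), toluene, 0 °C → rt; then NaOAc, EtOH, 50 °C in the same flask; aq. NH4Cl
Reagents that add atoms: none
Why: The bromomagnesium phenoxide 17 binds the carbonyl oxygen of 16 and delivers the acyl carbon to the only unsubstituted ring carbon through a six-membered chelate (metal-template ortho-acylation, a Friedel–Crafts acylation run under basic conditions), which forms the C4–C4a bond and gives the bromomagnesium chelate of chalcone 18; the neighbouring phenoxide then adds to the chelation-activated enone (oxa-Michael addition) and forms the O1–C2 bond. The closest known reaction type is the exclusive ortho-acylation of aryloxymagnesium bromides with α,β-unsaturated acyl chlorides to 2'-hydroxychalcones, joined to the base-mediated isomerization of 2',6'-dihydroxychalcones to 5-hydroxyflavanones. Ring C closes in the 6-endo-trig mode. The new stereocenter C2 arises without control, because both enone faces are open and the closure is reversible under base, so 19 should be racemic and the (2S) series is selected in step 10. The step needs acylation at carbon over oxygen and 1,2- over 1,4-attack on the enoyl chloride, both secured by the chelate geometry in a non-coordinating solvent; it needs no regiocontrol, because ring A of 8 has a single free carbon flanked by two mirror-related hydroxyls, the unused one becoming the hydrogen-bonded 5-OH, and the absence of free acid spares the prenyl groups and the chromene.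

**Step 10**
Reactants: 19 rac-5,7-dihydroxy-2-(2,2-dimethyl-2H-chromen-6-yl)-6,8-bis(3-methylbut-2-en-1-yl)-2,3-dihydro-4H-chromen-4-one
Product: 20 (2S)-5,7-dihydroxy-2-(2,2-dimethyl-2H-chromen-6-yl)-6,8-bis(3-methylbut-2-en-1-yl)-2,3-dihydro-4H-chromen-4-one
Conditions: RuCl(p-cymene)[(R,R)-TsDPEN] (cat.), HCO2H/Et3N (5:2), EtOAc, rt, stopped near half conversion; chromatography
Reagents that add atoms: none
Why: In this Noyori–Ikariya asymmetric transfer hydrogenation run as a kinetic resolution, RuCl(p-cymene)[(R,R)-TsDPEN], by its usual sense for aryl ketones, should reduce the (2R)-enantiomer to the cis-(2R,4R)-flavan-4-ol (hydride delivered anti to the equatorial aryl group) and leave the (2S)-flavanone, while the alkenes stay untouched and the acidic medium prevents opening of ring C.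

**Compound list**
1 | benzene-1,3,5-triol (phloroglucinol) | Oc1cc(O)cc(O)c1 | starting material
2 | 1,3,5-tris(methoxymethoxy)benzene | COCOc1cc(OCOC)cc(OCOC)c1 | intermediate
3 | 1-bromo-3-methylbut-2-ene (prenyl bromide) | CC(C)=CCBr | starting material
4 | [2,4,6-tris(methoxymethoxy)phenyl]lithium | [Li]c1c(OCOC)cc(OCOC)cc1OCOC | intermediate
5 | 1,3,5-tris(methoxymethoxy)-2-(3-methylbut-2-en-1-yl)benzene | CC(C)=CCc1c(OCOC)cc(OCOC)cc1OCOC | intermediate
6 | [2,4,6-tris(methoxymethoxy)-3-(3-methylbut-2-en-1-yl)phenyl]lithium | CC(C)=CCc1c(OCOC)cc(OCOC)c([Li])c1OCOC | intermediate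
7 | 1,3,5-tris(methoxymethoxy)-2,4-bis(3-methylbut-2-en-1-yl)benzene | CC(C)=CCc1c(OCOC)cc(OCOC)c(CC=C(C)C)c1OCOC | intermediate
8 | 2,4-bis(3-methylbut-2-en-1-yl)benzene-1,3,5-triol | CC(C)=CCc1c(O)cc(O)c(CC=C(C)C)c1O | intermediate
9 | 4-hydroxybenzaldehyde | O=Cc1ccc(O)cc1 | starting material
10 | 3-chloro-3-methylbut-1-yne | C#CC(C)(C)Cl | starting material
11 | 4-[(2-methylbut-3-yn-2-yl)oxy]benzaldehyde | C#CC(C)(C)Oc1ccc(C=O)cc1 | intermediate
12 | 2,2-dimethyl-2H-chromene-6-carbaldehyde | CC1(C)C=Cc2cc(C=O)ccc2O1 | intermediate
13 | propanedioic acid (malonic acid) | OC(=O)CC(=O)O | starting material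
14 | 2-[(2,2-dimethyl-2H-chromen-6-yl)methylidene]propanedioic acid | OC(=O)C(=Cc1ccc2OC(C)(C)C=Cc2c1)C(=O)O | intermediate
15 | (2E)-3-(2,2-dimethyl-2H-chromen-6-yl)prop-2-enoic acid | OC(=O)/C=C/c1ccc2OC(C)(C)C=Cc2c1 | intermediate
16 | (2E)-3-(2,2-dimethyl-2H-chromen-6-yl)prop-2-enoyl chloride | ClC(=O)/C=C/c1ccc2OC(C)(C)C=Cc2c1 | intermediate
17 | tris(bromomagnesium) 2,4-bis(3-methylbut-2-en-1-yl)benzene-1,3,5-triolate | CC(C)=CCc1c(O[Mg]Br)cc(O[Mg]Br)c(CC=C(C)C)c1O[Mg]Br | intermediate
18 | (2E)-3-(2,2-dimethyl-2H-chromen-6-yl)-1-[2,4,6-trihydroxy-3,5-bis(3-methylbut-2-en-1-yl)phenyl]prop-2-en-1-one | CC(C)=CCc1c(O)c(CC=C(C)C)c(O)c(C(=O)/C=C/c2ccc3OC(C)(C)C=Cc3c2)c1O | intermediate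
19 | rac-5,7-dihydroxy-2-(2,2-dimethyl-2H-chromen-6-yl)-6,8-bis(3-methylbut-2-en-1-yl)-2,3-dihydro-4H-chromen-4-one | CC(C)=CCc1c(O)c(CC=C(C)C)c2c(c1O)C(=O)CC(c1ccc3c(c1)C=CC(C)(C)O3)O2 | intermediate
20 | (2S)-5,7-dihydroxy-2-(2,2-dimethyl-2H-chromen-6-yl)-6,8-bis(3-methylbut-2-en-1-yl)-2,3-dihydro-4H-chromen-4-one | CC(C)=CCc1c(O)c(CC=C(C)C)c2c(c1O)C(=O)C[C@@H](c1ccc3c(c1)C=CC(C)(C)O3)O2 | target

**Step count**
Total steps: 10. Longest linear sequence: 6 steps (steps 1, 2, 3, 4, 9, 10; the branch of steps 5, 6, 7, 8, 9, 10 is equally long).

**Steps most likely to fail**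

1. Step 9. Acylation may take place at a phenoxide oxygen instead of being delivered to carbon, the ring carbon may attack the enoyl chloride in the conjugate sense, or the sequence may stall at the open chalcone. The fallback sets out from 7 and 16 and returns at 19. Compound 16 is treated with N,O-dimethylhydroxylamine hydrochloride and pyridine to give the Weinreb amide (2E)-3-(2,2-dimethyl-2H-chromen-6-yl)-N-methoxy-N-methylprop-2-enamide F1. Compound 7 is lithiated with n-BuLi at its last ring C–H, again between two MOM ethers, to [2,4,6-tris(methoxymethoxy)-3,5-bis(3-methylbut-2-en-1-yl)phenyl]lithium F2. F2 adds to the carbonyl group of F1 (Weinreb ketone synthesis) and should give the protected chalcone (2E)-3-(2,2-dimethyl-2H-chromen-6-yl)-1-[2,4,6-tris(methoxymethoxy)-3,5-bis(3-methylbut-2-en-1-yl)phenyl]prop-2-en-1-one F3. Methanolic HCl then removes the MOM groups and the freed chalcone 18 closes to 19, with NaOAc in EtOH if needed. In this fallback the two ring C bonds are made in separate operations.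

2. Step 10. Hydride transfer to the hydrogen-bonded, electron-rich ketone may be slow or may discriminate poorly between the enantiomers, and the free phenols may bind the catalyst. The fallback sets out from 19 and returns at 20. Preparative chromatography on a polysaccharide-carbamate chiral stationary phase separates the enantiomers directly, and the (2S) fraction is 20. No bond is made and no new compound arises (F0).

3. Step 4. During MOM cleavage a prenyl group may cyclize onto a freed neighbouring phenol, HCl or methanol may add across a prenyl alkene, and the electron-rich triol may be oxidized by air. The fallback sets out from 1 and 3 and returns at 8. Phloroglucinol is C-prenylated twice with 3 in aqueous KOH at 0 °C (C-alkylation of the ambident phenoxide), and 8 is separated by chromatography from mono- and triprenylated material. No protecting group and no acid are used, and no new compound arises (F0).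

**Further compounds**
F1 | step 9 | (2E)-3-(2,2-dimethyl-2H-chromen-6-yl)-N-methoxy-N-methylprop-2-enamide | CON(C)C(=O)/C=C/c1ccc2OC(C)(C)C=Cc2c1
F2 | step 9 | [2,4,6-tris(methoxymethoxy)-3,5-bis(3-methylbut-2-en-1-yl)phenyl]lithium | CC(C)=CCc1c(OCOC)c([Li])c(OCOC)c(CC=C(C)C)c1OCOC
F3 | step 9 | (2E)-3-(2,2-dimethyl-2H-chromen-6-yl)-1-[2,4,6-tris(methoxymethoxy)-3,5-bis(3-methylbut-2-en-1-yl)phenyl]prop-2-en-1-one | CC(C)=CCc1c(OCOC)c(C(=O)/C=C/c2ccc3OC(C)(C)C=Cc3c2)c(OCOC)c(CC=C(C)C)c1OCOC
F0 | step 10 | none | none
F0 | step 4 | none | none
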